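## Retrosynthetic overview

1. The C1–Br bond comes last, by hydrogen-atom-transfer hydrogenation of a C1=C2 vinyl bromide made from a C1 ketone; the C11 carbinol comes from exo-selective Markovnikov hydration of a norbornene.
2. Ring B and both rings of the bicyclo[2.2.1]heptane come together from an intramolecular Diels–Alder reaction of a 1-alkyl-2-isopropylcyclopentadiene with a C6=C14 vinyl group on ring A.
3. The diene arm comes from B-alkyl Suzuki coupling of a C8=C9 vinyl group with 2-iodocyclopentenone, and the C4 carbinol from methyl addition to a ring A cyclohexanone.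
4. Ring A comes from a Claisen ring contraction of an eight-membered cyclic enol ether (a 2-alkylidene oxocene): C5–C10 forms and O–C8 breaks. The enabling feature is a ring oxygen that is allylic to the ring (Z)-alkene (O–C8–C9=C10) and carries the exocyclic enol ether C4=C5, with C5 and C10 held 1,5 across the ring by the C1–C2–C3 bridge.
5. The oxocene comes from oxa-Michael addition of allyl alcohol to an ynoate, ring-closing metathesis and ester reduction; its single stereocentre (C1–O) comes from a CBS reduction. Ring order: oxocene, then ring A, then ring B with the norbornane.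

Key step: step 10

Remark: locants are my own. Ring A is C1 (CHBr), C2, C3, C4 (C(OH)CH3), C5 (CH), C10 (C–CH3); ring B is C5–C6–C7–C8–C9–C10; the bicyclo[2.2.1]heptane is C6, C7 (bridgehead), C11 (isopropyl carbinol), C12, C13 (bridgehead), C14 (between C13 and C6), C15 (one-carbon bridge). β is the face of the C10 methyl; on these locants the target is (1S,4R,5S,6S,7R,10S,11R,13R), i.e. 1β-Br, 4β-OH, 5α-H, 6β-H, 10β-CH3, 11-OH exo. Pent-4-ynoyl chloride and 2-iodocyclopent-2-en-1-one are taken as purchased.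

## Route

Step 1
Reactants: 1 pent-4-ynoyl chloride
Product: 2 N-methoxy-N-methylpent-4-ynamide
Conditions: MeNHOMe·HCl, pyridine, CH2Cl2, 0 °C → rt
Reagents that add atoms: N,O-dimethylhydroxylamine hydrochloride, CNOC.Cl
Why: Acyl substitution of the acid chloride by the amine (Weinreb amide formation); no stereocentre is formed.

Step 2
Reactants: 2 N-methoxy-N-methylpent-4-ynamide
Product: 3 2-methylhept-1-en-6-yn-3-one
Conditions: isopropenylmagnesium bromide (2.2 equiv), THF, −20 → 0 °C; inverse quench into cold aq NH4Cl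
Reagents that add atoms: isopropenylmagnesium bromide, CC(=C)[Mg]Br
Why: Weinreb ketone synthesis, in which the chelated tetrahedral adduct survives until the quench, so the α-methylene ketone should be released only on work-up and escape over-addition and conjugate addition (the extra equivalent covers the alkyne C–H).

Step 3
Reactants: 3 2-methylhept-1-en-6-yn-3-one
Product: 4 (R)-2-methylhept-1-en-6-yn-3-ol
Conditions: (S)-2-methyl-CBS-oxazaborolidine (10 mol%), catecholborane, toluene, −78 °C; aq NaOH wash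
Reagents that add atoms: none
Why: Corey–Bakshi–Shibata reduction, in which the isopropenyl group is the large substituent, so the (S)-catalyst should deliver hydride to give the (R)-carbinol (future C1) while catecholborane at −78 °C leaves alkyne and alkene untouched.

Step 4
Reactants: 4 (R)-2-methylhept-1-en-6-yn-3-ol
Product: 5 (R)-tert-butyldimethyl[(2-methylhept-1-en-6-yn-3-yl)oxy]silane
Conditions: TBSCl, imidazole, DMF, rt
Reagents that add atoms: tert-butyldimethylsilyl chloride, CC(C)(C)[Si](C)(C)Cl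
Why: Silylation of the secondary allylic alcohol; the stereocentre is untouched.

Step 5
Reactants: 5 (R)-tert-butyldimethyl[(2-methylhept-1-en-6-yn-3-yl)oxy]silane
Product: 7 methyl (R)-6-[(tert-butyldimethylsilyl)oxy]-7-methyloct-7-en-2-ynoate, via lithium acetylide 6 (not isolated)
Conditions: n-BuLi, THF, −78 °C; ClCO2Me, −78 → 0 °C
Reagents that add atoms: methyl chloroformate, COC(=O)Cl
Why: C-acylation of the lithium acetylide by the chloroformate gives the alkynoate; no stereocentre is affected.

Step 6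
Reactants: 7 methyl (R)-6-[(tert-butyldimethylsilyl)oxy]-7-methyloct-7-en-2-ynoate
Product: 8 methyl (2E,6R)-3-(allyloxy)-6-[(tert-butyldimethylsilyl)oxy]-7-methylocta-2,7-dienoate
Conditions: allyl alcohol (3 equiv), PBu3 (10 mol%), CH2Cl2, 0 °C → rt
Reagents that add atoms: allyl alcohol, C=CCO
Why: Phosphine-catalysed oxa-Michael addition to the alkynoate, whose reversibility should funnel the product to the more stable (E)-β-alkoxyacrylate (alkoxy trans to ester), the geometry that later fixes C5.

Step 7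
Reactants: 8 methyl (2E,6R)-3-(allyloxy)-6-[(tert-butyldimethylsilyl)oxy]-7-methylocta-2,7-dienoate
Product: 9 methyl (2E)-2-[(5R,6Z)-5-[(tert-butyldimethylsilyl)oxy]-6-methyl-3,4,5,8-tetrahydro-2H-oxocin-2-ylidene]acetate
Conditions: second-generation Hoveyda–Grubbs catalyst (10 mol%), toluene (2 mM), 80 °C, argon sparge
Reagents that add atoms: none
Why: Ring-closing olefin metathesis to the oxocene, in which the ring imposes the (Z)-geometry on the new trisubstituted alkene, the planar β-alkoxyacrylate unit pre-organises the chain and the electron-poor enoate alkene stays inert.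

Step 8
Reactants: 9 methyl (2E)-2-[(5R,6Z)-5-[(tert-butyldimethylsilyl)oxy]-6-methyl-3,4,5,8-tetrahydro-2H-oxocin-2-ylidene]acetate
Product: 10 (2E)-2-[(5R,6Z)-5-[(tert-butyldimethylsilyl)oxy]-6-methyl-3,4,5,8-tetrahydro-2H-oxocin-2-ylidene]ethan-1-ol
Conditions: i-Bu2AlH (2.5 equiv), CH2Cl2, −78 → −20 °C; aq KNa tartrate, Et3N
Reagents that add atoms: none
Why: Aluminium hydride 1,2-reduction of the vinylogous carbonate ester to the allylic alcohol, which should keep the (E)-enol ether geometry.

Step 9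
Reactants: 10 (2E)-2-[(5R,6Z)-5-[(tert-butyldimethylsilyl)oxy]-6-methyl-3,4,5,8-tetrahydro-2H-oxocin-2-ylidene]ethan-1-ol
Product: 11 (5R,6Z)-5-[(tert-butyldimethylsilyl)oxy]-2-{(E)-2-[(tert-butyldimethylsilyl)oxy]ethylidene}-6-methyl-3,4,5,8-tetrahydro-2H-oxocine
Conditions: TBSCl, imidazole, DMF, 0 °C → rt
Reagents that add atoms: tert-butyldimethylsilyl chloride, CC(C)(C)[Si](C)(C)Cl
Why: Silylation of the primary allylic alcohol under basic conditions that spare the acid-labile enol ether.

Step 10
Reactants: 11 (5R,6Z)-5-[(tert-butyldimethylsilyl)oxy]-2-{(E)-2-[(tert-butyldimethylsilyl)oxy]ethylidene}-6-methyl-3,4,5,8-tetrahydro-2H-oxocine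
Product: 12 (2R,3S,4R)-4-[(tert-butyldimethylsilyl)oxy]-2-{[(tert-butyldimethylsilyl)oxy]methyl}-3-methyl-3-vinylcyclohexan-1-one
Conditions: toluene (0.02 M), 2,6-di-tert-butyl-4-methylpyridine (0.2 equiv), silylated sealed tube, 170 °C
Reagents that add atoms: none
Why: Thermal [3,3]-sigmatropic (Claisen) rearrangement of the cyclic allyl vinyl ether: the exocyclic enol-ether carbon C5 bonds to the ring-alkene carbon C10 while the allylic O–C8 bond breaks, so the eight-membered ring contracts by two atoms to the ring A cyclohexanone and C8/C9 are expelled as the vinyl group; the closest known reaction type is the Claisen ring contraction of enol ethers and ketene acetals derived from medium-ring unsaturated lactones. Ring A closes by a suprafacial bond across the 1,5-positions of the oxocene, and the three-carbon C1–C2–C3 bridge between the termini allows only the chair-like six-membered pericyclic array (in the boat array C1 and C3 are too far apart to be spanned by C2). The quaternary centre C10 is fixed by the (Z)-geometry that the ring imposes on C9=C10, and C5 by the (E)-geometry of the exocyclic enol ether, which in the chair array places the CH2OTBS arm anti to the new vinyl group and syn to the methyl group. The alkene face is chosen by the C1 silyloxy group, which sits equatorial on the nascent ring and anti to the forming bond, whereas in the other chair it would be 1,3-diaxial to the CH2OTBS arm. The step needs the enol ether to keep its geometry and position until it rearranges, which the hindered pyridine buffer and silylated glass should secure; relief of ring strain and C=O formation drive it.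

Step 11
Reactants: 12 (2R,3S,4R)-4-[(tert-butyldimethylsilyl)oxy]-2-{[(tert-butyldimethylsilyl)oxy]methyl}-3-methyl-3-vinylcyclohexan-1-one
Product: 13 (1R,2R,3S,4R)-4-[(tert-butyldimethylsilyl)oxy]-2-{[(tert-butyldimethylsilyl)oxy]methyl}-1,3-dimethyl-3-vinylcyclohexan-1-ol
Conditions: MeMgBr, CeCl3, THF, −78 °C; aq NH4Cl
Reagents that add atoms: methylmagnesium bromide, C[Mg]Br
Why: 1,2-Addition of the weakly basic organocerium reagent (no enolisation, no β-elimination of the silyloxymethyl arm), in which the chair with both carbon arms equatorial has the C10 methyl axial and blocks axial attack, so methyl should enter equatorially and leave the C4 hydroxyl axial and β.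

Step 12
Reactants: 13 (1R,2R,3S,4R)-4-[(tert-butyldimethylsilyl)oxy]-2-{[(tert-butyldimethylsilyl)oxy]methyl}-1,3-dimethyl-3-vinylcyclohexan-1-ol; 14 2-iodocyclopent-2-en-1-one
Product: 16 (1R,2R,3S,4R)-4-[(tert-butyldimethylsilyl)oxy]-2-{[(tert-butyldimethylsilyl)oxy]methyl}-1,3-dimethyl-3-[2-(5-oxocyclopent-1-en-1-yl)ethyl]cyclohexan-1-ol, via alkylborane 15 (not isolated)
Conditions: 9-BBN (2.5 equiv), THF, 0 °C → rt; then 14, PdCl2(dppf) (5 mol%), AsPh3, Cs2CO3, DMF/THF/H2O, rt
Reagents that add atoms: none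
Why: Anti-Markovnikov hydroboration of the only terminal alkene followed by B-alkyl Suzuki–Miyaura coupling with the α-iodoenone joins C8 to C7 without touching a stereocentre.

Step 13
Reactants: 16 (1R,2R,3S,4R)-4-[(tert-butyldimethylsilyl)oxy]-2-{[(tert-butyldimethylsilyl)oxy]methyl}-1,3-dimethyl-3-[2-(5-oxocyclopent-1-en-1-yl)ethyl]cyclohexan-1-ol
Product: 17 (1R,2R,3S,4R)-4-[(tert-butyldimethylsilyl)oxy]-2-{[(tert-butyldimethylsilyl)oxy]methyl}-3-[2-(5-hydroxy-5-isopropylcyclopent-1-en-1-yl)ethyl]-1,3-dimethylcyclohexan-1-ol (both epimers at the cyclopentenol carbon)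
Conditions: i-PrMgCl, CeCl3, THF, −78 °C; aq NH4Cl
Reagents that add atoms: isopropylmagnesium chloride, CC(C)[Mg]Cl
Why: Organocerium 1,2-addition to the enone carbonyl (future C11), whose new carbinol configuration does not matter because the centre becomes sp2 in step 17.

Step 14
Reactants: 17 (1R,2R,3S,4R)-4-[(tert-butyldimethylsilyl)oxy]-2-{[(tert-butyldimethylsilyl)oxy]methyl}-3-[2-(5-hydroxy-5-isopropylcyclopent-1-en-1-yl)ethyl]-1,3-dimethylcyclohexan-1-ol
Product: 18 (1R,2R,3S,4R)-2-(hydroxymethyl)-3-[2-(5-hydroxy-5-isopropylcyclopent-1-en-1-yl)ethyl]-1,3-dimethylcyclohexane-1,4-diol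
Conditions: Bu4NF (4 equiv), THF, rt → 45 °C
Reagents that add atoms: none
Why: Fluoride-mediated cleavage of both silyl ethers under basic conditions that spare the tertiary allylic alcohol.

Step 15
Reactants: 18 (1R,2R,3S,4R)-2-(hydroxymethyl)-3-[2-(5-hydroxy-5-isopropylcyclopent-1-en-1-yl)ethyl]-1,3-dimethylcyclohexane-1,4-diol
Product: 19 (1S,2S,6R)-6-hydroxy-2-[2-(5-hydroxy-5-isopropylcyclopent-1-en-1-yl)ethyl]-2,6-dimethyl-3-oxocyclohexane-1-carbaldehyde
Conditions: Dess–Martin periodinane (2.5 equiv), NaHCO3, CH2Cl2, 0 °C → rt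
Reagents that add atoms: none
Why: Dess–Martin oxidation takes the primary alcohol to the C6 aldehyde and the secondary alcohol to the C1 ketone in one operation, while the tertiary alcohols cannot react.

Step 16
Reactants: 19 (1S,2S,6R)-6-hydroxy-2-[2-(5-hydroxy-5-isopropylcyclopent-1-en-1-yl)ethyl]-2,6-dimethyl-3-oxocyclohexane-1-carbaldehyde
Product: 20 (2S,3S,4R)-4-hydroxy-2-[2-(5-hydroxy-5-isopropylcyclopent-1-en-1-yl)ethyl]-2,4-dimethyl-3-vinylcyclohexan-1-one
Conditions: CH2(ZnI)2 (from CH2I2 and Zn), THF, 0 °C → rt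
Reagents that add atoms: diiodomethane, ICI
Why: Takai-type methylenation with the non-basic geminal dizinc reagent, which is selective for the aldehyde over the hindered ketone and should avoid epimerisation at C5 and retro-aldol cleavage of the β-hydroxy aldehyde.

Step 17
Reactants: 20 (2S,3S,4R)-4-hydroxy-2-[2-(5-hydroxy-5-isopropylcyclopent-1-en-1-yl)ethyl]-2,4-dimethyl-3-vinylcyclohexan-1-one
Product: 22 tetracyclic hydroxy ketone (4R,5S,6S,7R,10S,13R): C1 ketone, 4β-OH, 5α-H, 6β-H, 10β-CH3, C11=C12 alkene with isopropyl on C11, via cyclopentadiene 21 (not isolated)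
Conditions: PPTS (10 mol%), toluene (5 mM), 40 °C; then Et3N, 150 °C, sealed tube
Reagents that add atoms: none
Why: Acid-catalysed dehydration of the tertiary allylic alcohol gives the cyclopentadiene, whose isomers interconvert by [1,5]-hydrogen shifts, and the 1-alkyl-2-isopropyl isomer is trapped by an intramolecular Diels–Alder reaction with the C6=C14 vinyl group in which the four-atom tether forces C5 exo at C6 and a chair-like ring B with the dienophile carbon C14 equatorial (the alternative puts it syn-axial to the C10 methyl), setting C6, C7 and C13.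

Step 18
Reactants: 22 tetracyclic hydroxy ketone (4R,5S,6S,7R,10S,13R)
Product: 23 tetracyclic keto diol (4R,5S,6S,7R,10S,11R,13R): as 22 with C12 as CH2 and C11 bearing exo-OH and endo-isopropyl
Conditions: Co(acac)2 (20 mol%), PhSiH3, O2 (1 atm), i-PrOH, rt
Reagents that add atoms: dioxygen, O=O
Why: Mukaiyama hydration, in which hydrogen-atom transfer to C12 gives the tertiary C11 norbornyl radical that is trapped by O2 on its open exo face, so the Markovnikov carbinol should form with exo-OH and endo-isopropyl.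

Step 19
Reactants: 23 tetracyclic keto diol (4R,5S,6S,7R,10S,11R,13R)
Product: 25 vinyl bromide (4R,5S,6S,7R,10S,11R,13R): as 23 with C1(Br)=C2 in place of the ketone, via hydrazone 24 (not isolated)
Conditions: N2H4·H2O, Et3N, EtOH, 80 °C; evaporate; NBS, pyridine, −10 °C → rt
Reagents that add atoms: N-bromosuccinimide, O=C1CCC(=O)N1Br
Why: Barton-type vinyl halide synthesis, in which NBS oxidises the hydrazone via the diazo compound to an α-bromo cation that can lose a proton only from C2 (C10 is quaternary), giving the C1=C2 vinyl bromide while the tertiary alcohols stay inert.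

Step 20
Reactants: 25 vinyl bromide (4R,5S,6S,7R,10S,11R,13R)
Product: 26 target CNP0362628.1, (1S,4R,5S,6S,7R,10S,11R,13R)-bromo diol
Conditions: Mn(dpm)3 (10 mol%), PhSiH3, t-BuOOH, i-PrOH, rt, argon
Reagents that add atoms: none
Why: Metal-hydride hydrogen-atom-transfer hydrogenation, a method that reduces alkenyl halides without cleaving the C–Br bond: hydrogen adds first to C2, and the α-bromo radical at C1 should be quenched on the α face, anti to the axial C10 methyl, leaving bromine equatorial and β.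

## Compound list

1 | pent-4-ynoyl chloride | C#CCCC(=O)Cl | starting material
2 | N-methoxy-N-methylpent-4-ynamide | C#CCCC(=O)N(C)OC | intermediate
3 | 2-methylhept-1-en-6-yn-3-one | C#CCCC(=O)C(C)=C | intermediate
4 | (R)-2-methylhept-1-en-6-yn-3-ol | C#CCC[C@@H](O)C(C)=C | intermediate
5 | (R)-tert-butyldimethyl[(2-methylhept-1-en-6-yn-3-yl)oxy]silane | C#CCC[C@@H](O[Si](C)(C)C(C)(C)C)C(C)=C | intermediate
6 | lithium acetylide of 5 | [Li]C#CCC[C@@H](O[Si](C)(C)C(C)(C)C)C(C)=C | intermediate
7 | methyl (R)-6-[(tert-butyldimethylsilyl)oxy]-7-methyloct-7-en-2-ynoate | COC(=O)C#CCC[C@@H](O[Si](C)(C)C(C)(C)C)C(C)=C | intermediate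
8 | methyl (2E,6R)-3-(allyloxy)-6-[(tert-butyldimethylsilyl)oxy]-7-methylocta-2,7-dienoate | COC(=O)/C=C(/OCC=C)CC[C@@H](O[Si](C)(C)C(C)(C)C)C(C)=C | intermediate
9 | methyl (2E)-2-[(5R,6Z)-5-[(tert-butyldimethylsilyl)oxy]-6-methyl-3,4,5,8-tetrahydro-2H-oxocin-2-ylidene]acetate | COC(=O)/C=C1\CC[C@@H](O[Si](C)(C)C(C)(C)C)/C(C)=C\CO1 | intermediate
10 | (2E)-2-[(5R,6Z)-5-[(tert-butyldimethylsilyl)oxy]-6-methyl-3,4,5,8-tetrahydro-2H-oxocin-2-ylidene]ethan-1-ol | OC/C=C1\CC[C@@H](O[Si](C)(C)C(C)(C)C)/C(C)=C\CO1 | intermediate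
11 | (5R,6Z)-5-[(tert-butyldimethylsilyl)oxy]-2-{(E)-2-[(tert-butyldimethylsilyl)oxy]ethylidene}-6-methyl-3,4,5,8-tetrahydro-2H-oxocine | CC(C)(C)[Si](C)(C)OC/C=C1\CC[C@@H](O[Si](C)(C)C(C)(C)C)/C(C)=C\CO1 | intermediate
12 | (2R,3S,4R)-4-[(tert-butyldimethylsilyl)oxy]-2-{[(tert-butyldimethylsilyl)oxy]methyl}-3-methyl-3-vinylcyclohexan-1-one | CC(C)(C)[Si](C)(C)OC[C@H]1[C@](C)(C=C)[C@H](O[Si](C)(C)C(C)(C)C)CCC1=O | intermediate
13 | (1R,2R,3S,4R)-4-[(tert-butyldimethylsilyl)oxy]-2-{[(tert-butyldimethylsilyl)oxy]methyl}-1,3-dimethyl-3-vinylcyclohexan-1-ol | CC(C)(C)[Si](C)(C)OC[C@H]1[C@](C)(C=C)[C@H](O[Si](C)(C)C(C)(C)C)CC[C@@]1(C)O | intermediate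
14 | 2-iodocyclopent-2-en-1-one | O=C1CCC=C1I | starting material
15 | B-alkyl-9-borabicyclo[3.3.1]nonane from 13 (boron on the terminal carbon of the former vinyl group) | CC(C)(C)[Si](C)(C)OC[C@H]1[C@](C)(CCB2C3CCCC2CCC3)[C@H](O[Si](C)(C)C(C)(C)C)CC[C@@]1(C)O | intermediate
16 | (1R,2R,3S,4R)-4-[(tert-butyldimethylsilyl)oxy]-2-{[(tert-butyldimethylsilyl)oxy]methyl}-1,3-dimethyl-3-[2-(5-oxocyclopent-1-en-1-yl)ethyl]cyclohexan-1-ol | CC(C)(C)[Si](C)(C)OC[C@H]1[C@](C)(CCC2=CCCC2=O)[C@H](O[Si](C)(C)C(C)(C)C)CC[C@@]1(C)O | intermediate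
17 | (1R,2R,3S,4R)-4-[(tert-butyldimethylsilyl)oxy]-2-{[(tert-butyldimethylsilyl)oxy]methyl}-3-[2-(5-hydroxy-5-isopropylcyclopent-1-en-1-yl)ethyl]-1,3-dimethylcyclohexan-1-ol (both epimers at the cyclopentenol carbon) | CC(C)(C)[Si](C)(C)OC[C@H]1[C@](C)(CCC2=CCCC2(O)C(C)C)[C@H](O[Si](C)(C)C(C)(C)C)CC[C@@]1(C)O | intermediate
18 | (1R,2R,3S,4R)-2-(hydroxymethyl)-3-[2-(5-hydroxy-5-isopropylcyclopent-1-en-1-yl)ethyl]-1,3-dimethylcyclohexane-1,4-diol | OC[C@H]1[C@](C)(CCC2=CCCC2(O)C(C)C)[C@H](O)CC[C@@]1(C)O | intermediate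
19 | (1S,2S,6R)-6-hydroxy-2-[2-(5-hydroxy-5-isopropylcyclopent-1-en-1-yl)ethyl]-2,6-dimethyl-3-oxocyclohexane-1-carbaldehyde | O=C[C@H]1[C@](C)(CCC2=CCCC2(O)C(C)C)C(=O)CC[C@@]1(C)O | intermediate
20 | (2S,3S,4R)-4-hydroxy-2-[2-(5-hydroxy-5-isopropylcyclopent-1-en-1-yl)ethyl]-2,4-dimethyl-3-vinylcyclohexan-1-one | C=C[C@H]1[C@](C)(CCC2=CCCC2(O)C(C)C)C(=O)CC[C@@]1(C)O | intermediate
21 | (2S,3S,4R)-4-hydroxy-2-[2-(2-isopropylcyclopenta-1,3-dien-1-yl)ethyl]-2,4-dimethyl-3-vinylcyclohexan-1-one (reactive cyclopentadiene isomer) | C=C[C@H]1[C@](C)(CCC2=C(C(C)C)C=CC2)C(=O)CC[C@@]1(C)O | intermediate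
22 | tetracyclic hydroxy ketone (4R,5S,6S,7R,10S,13R): C1 ketone, 4β-OH, 5α-H, 6β-H, 10β-CH3, C11=C12 with isopropyl on C11 | CC(C)C1=C[C@@H]2C[C@H]3[C@H]4[C@](C)(CC[C@@]31C2)C(=O)CC[C@@]4(C)O | intermediate
23 | tetracyclic keto diol (4R,5S,6S,7R,10S,11R,13R): C1 ketone, 11-exo-OH, 11-endo-isopropyl | CC(C)[C@]1(O)C[C@@H]2C[C@H]3[C@H]4[C@](C)(CC[C@@]31C2)C(=O)CC[C@@]4(C)O | intermediate
24 | C1 hydrazone of 23 | CC(C)[C@]1(O)C[C@@H]2C[C@H]3[C@H]4[C@](C)(CC[C@@]31C2)C(=NN)CC[C@@]4(C)O | intermediate
25 | vinyl bromide (4R,5S,6S,7R,10S,11R,13R): C1(Br)=C2, diol as in 23 | CC(C)[C@]1(O)C[C@@H]2C[C@H]3[C@H]4[C@](C)(CC[C@@]31C2)C(Br)=CC[C@@]4(C)O | intermediate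
26 | CNP0362628.1, (1S,4R,5S,6S,7R,10S,11R,13R)-bromo diol | CC(C)[C@]1(O)C[C@@H]2C[C@H]3[C@H]4[C@](C)(CC[C@@]31C2)[C@@H](Br)CC[C@@]4(C)O | target

## Step count and risks

Total step count: 20. Longest linear sequence: 20 steps (1 to 26; 14 is purchased).

Steps most likely to fail:

Step 7 (ring-closing metathesis). The eight-membered ring may close more slowly than the diene oligomerises, and the 1,1-disubstituted alkene next to the silyloxy group may not be taken up by the ruthenium carbene. The fallback closes the oxocene through the C–O bond instead. It sets out from Weinreb amide 2: addition of (Z)-alkenyllithium F1 (from 4-methoxybenzyl (Z)-3-iodobut-2-enyl ether and t-BuLi) should give (Z)-enone F2. CBS reduction as in step 3 should give (R)-alcohol F3, silylation the silyl ether F4, carboxylation of the alkyne (n-BuLi, ClCO2Me) ynoate F5, and DDQ the (Z)-hydroxy ynoate F6. Intramolecular oxa-Michael addition of F6 (PBu3 cat., high dilution) would close the ring with the (Z)-alkene already in place and comes back to the route at cyclic enoate 9.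

Step 10 (Claisen ring contraction). At 170 °C the enol ether may isomerise (E to Z, or migration of the exocyclic double bond into the ring), or the allylic silyl ether may be lost as silanol before the sigmatropic shift; either would erode C5 or consume 11. The fallback is a Lewis-acid-promoted rearrangement–reduction at low temperature in place of the thermal step. It sets out from 11: i-Bu3Al (CH2Cl2, −78 °C → rt) coordinates the ring oxygen, should trigger the same C5–C10 bond formation through the same chair array, and reduces the aluminium-bound ketone in situ to cyclohexanol F7 (either C4 epimer). Dess–Martin oxidation of F7 comes back to the route at ketone 12.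

Step 19 (hydrazone formation and bromination). Condensation of hydrazine at the neopentyl-type C1 ketone may stall, and oxidation by NBS may stop at the geminal dibromide. The fallback uses enolate triflation and palladium-catalysed halide exchange. It sets out from keto diol 23: TMSOTf and 2,6-lutidine should give bis(trimethylsilyl) ether F8, and KHMDS with PhNTf2 the enol triflate F9 (the ketone can enolise only towards C2). Pd2(dba)3, t-BuBrettPhos and KBr should exchange triflate for bromide to give silylated vinyl bromide F10, and Bu4NF removes the silyl groups and comes back to the route at vinyl bromide 25.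

Further compounds
F1 | step 7 | [(E)-4-[(4-methoxybenzyl)oxy]but-2-en-2-yl]lithium | [Li]/C(C)=C\COCc1ccc(OC)cc1
F2 | step 7 | (Z)-8-[(4-methoxybenzyl)oxy]-6-methyloct-6-en-1-yn-5-one | C#CCCC(=O)/C(C)=C\COCc1ccc(OC)cc1
F3 | step 7 | (5R,6Z)-8-[(4-methoxybenzyl)oxy]-6-methyloct-6-en-1-yn-5-ol | C#CCC[C@@H](O)/C(C)=C\COCc1ccc(OC)cc1
F4 | step 7 | tert-butyldimethylsilyl ether of F3 | C#CCC[C@@H](O[Si](C)(C)C(C)(C)C)/C(C)=C\COCc1ccc(OC)cc1
F5 | step 7 | methyl (6R,7Z)-6-[(tert-butyldimethylsilyl)oxy]-9-[(4-methoxybenzyl)oxy]-7-methylnon-7-en-2-ynoate | COC(=O)C#CCC[C@@H](O[Si](C)(C)C(C)(C)C)/C(C)=C\COCc1ccc(OC)cc1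
F6 | step 7 | methyl (6R,7Z)-6-[(tert-butyldimethylsilyl)oxy]-9-hydroxy-7-methylnon-7-en-2-ynoate | COC(=O)C#CCC[C@@H](O[Si](C)(C)C(C)(C)C)/C(C)=C\CO
F7 | step 10 | (2R,3S,4R)-4-[(tert-butyldimethylsilyl)oxy]-2-{[(tert-butyldimethylsilyl)oxy]methyl}-3-methyl-3-vinylcyclohexan-1-ol (either epimer at C1 of the ring) | CC(C)(C)[Si](C)(C)OC[C@H]1[C@](C)(C=C)[C@H](O[Si](C)(C)C(C)(C)C)CCC1O
F8 | step 19 | bis(trimethylsilyl) ether of 23 | CC(C)[C@]1(O[Si](C)(C)C)C[C@@H]2C[C@H]3[C@H]4[C@](C)(CC[C@@]31C2)C(=O)CC[C@@]4(C)O[Si](C)(C)C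
F9 | step 19 | C1 enol triflate of F8 (C1=C2) | CC(C)[C@]1(O[Si](C)(C)C)C[C@@H]2C[C@H]3[C@H]4[C@](C)(CC[C@@]31C2)C(OS(=O)(=O)C(F)(F)F)=CC[C@@]4(C)O[Si](C)(C)C
F10 | step 19 | bis(trimethylsilyl) ether of 25 | CC(C)[C@]1(O[Si](C)(C)C)C[C@@H]2C[C@H]3[C@H]4[C@](C)(CC[C@@]31C2)C(Br)=CC[C@@]4(C)O[Si](C)(C)C
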